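Assumption: the carbinol carbon created in step 2 is the only stereocentre on the route and becomes the ketone carbon in step 7, so compounds 8 to 15 are carried as racemates; the target itself is achiral.

## Structural features

Preacredinone A is a benzophenone: two benzene rings joined only through one ketone carbon, with no ring fusion and no stereocentre, so no stereochemical relationships have to be set. Ring A is a 2,6-dimethoxyphenyl group. Ring B carries, in order, the ketone at C1, a free OH at C2, H at C3, CH3 at C4, OCH3 at C5 and CH2OAc at C6, so the carbonyl is flanked by four ortho substituents. The fragile groups are the primary benzylic acetate (cleaved or transferred by base, hydride and organometallic reagents) and the electron-rich 4-methoxyphenol of ring B (oxidised to a quinone by strong oxidants). At the carbinol oxidation level the diaryl carbon also ionises easily, because ring A and the ortho-phenol both stabilise a cation. The real difficulty is the contiguous, fully differentiated substitution of ring B together with the crowded aryl–C(=O)–aryl linkage, which resists late acylation or coupling. The key step exploits the para relationship of C2–OH and C5–OCH3 in ring B: a hydroquinone monomethyl ether is what results when a methoxycarbene carbon (C5) and a carbonyl ligand (C2) end up opposite each other in a new benzene ring. The C3–H/C4–CH3 pair then corresponds to an isopropenyl group and the C1/C6 pair to the two carbons of an alkyne.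

## Logic of the disconnections

16 to 15: the C=O at the carbon between the rings is traced back to a secondary carbinol (C–H and O–H restored). The cut is made here because a ketone conjugated to the alkyne would spoil the later ring construction, whereas a carbinol can be protected. The gain is a precursor whose oxygen can carry a bulky group. The demand on the forward step is an oxidant that attacks a crowded diaryl carbinol while sparing the 4-methoxyphenol ring and the acetate.

15 to 14: the O–H of the carbinol is replaced by an O–Si bond. The silyl ether is what survives ring construction and gives the carbinol arm its steric weight. The forward cleavage must not ionise the carbinol or move the acetate.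

14 to 5 and 12: three bonds of ring B are cut, C5–C6, C1–C2 and C2–C3. This dissolves the pentasubstituted ring into a three-carbon unit (C5, C4, C3) with its OCH3 and CH3 in 5, a metal-bound carbonyl that becomes C2, and a two-carbon alkyne (C1, C6) in 12. All five substituents of ring B are thereby placed by the connectivity of two simple components. The forward step must insert the unsymmetrical alkyne in one orientation only: the branched arm next to C2, the CH2OAc arm next to C5.

12 to 9 (through 11 and 10): the acetate ester C–O bond and the C–C bond between the alkyne terminus and the oxygenated CH2 carbon are cut. This leaves a terminal alkyne and a one-carbon electrophile. The forward step must metalate the alkyne C–H without touching the doubly activated C–H next to the silyl ether, and must acylate the resulting alkoxide in the same flask.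

9 to 8 to 6 and 7: the O–Si bond is cut, then the C–C bond between the carbinol carbon and the alkyne. This reduces the aryl arm to an aromatic aldehyde and a two-carbon nucleophile, both commercial. The forward demands are a simple carbonyl addition and silylation of a hydroxyl flanked by two ortho methoxy groups.

5 to 1 and 2 (through 4 and 3): the O–CH3 bond and the bond between the carbene carbon and the isopropenyl carbon are cut, then the C–Li bond is traced to C–Br. This leaves a vinyl halide and the metal carbonyl. The forward demand is clean generation of the vinyl organometallic and hard O-alkylation of the acyl metalate.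

## Other disconnections considered

Alternative 1: both aryl–carbonyl bonds are cut at once, giving the ring B iodide A1, carbon monoxide A2 and 2,6-dimethoxyphenylboronic acid A3. The forward step is a palladium-catalysed carbonylative Suzuki coupling: zerovalent palladium inserts into the C1–I bond of A1, A2 inserts, A3 transmetalates and reductive elimination would give the bis(methoxymethyl)-protected ketone A4.
- In its favour: it is convergent and the ketone appears at its final oxidation level, so there is no carbinol stereocentre and no oxidation next to a free phenol. On this point it is better than the chosen plan. The regiochemistry is fixed by the position of iodine, so the key step poses no regiochemical question; this is also better. The metal is catalytic rather than stoichiometric.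
- Against it: the product is a tetra-ortho-substituted diaryl ketone. The aroylpalladium species would have to transmetalate with a di-ortho-substituted boronic acid that protodeboronates readily under base, and direct biaryl coupling and dehalogenation would compete. A1 is itself a fully substituted arene that would have to be assembled by successive aromatic substitutions, which is the very problem the chosen plan avoids by building ring B.
- Step economy: after A4 two methoxymethyl groups must be removed and the primary alcohol acetylated selectively beside the phenol. That is two steps, equal to the chosen end-game, but the preparation of A1 would take clearly more steps than 5 and 12 together.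

Alternative 2: C1–C6 and C2–C3 of ring B are cut, leading to the furan–yne A5, an ether between the propargylic alcohol 8 of the chosen route and a 3-methoxy-4-methylfurfuryl unit. The forward step is a gold-catalysed furan–yne phenol synthesis: monovalent gold activates the terminal alkyne, the furan adds, and the arene oxide formed opens with transfer of the furan oxygen to C2, which would give the phthalan A6.
- In its favour: it is an isomerisation with complete atom economy and a catalytic metal, which is better than stoichiometric chromium. It is intramolecular, so the positions of OH, CH3 and OCH3 are fixed by the furan substitution; regiocontrol is at least equal and arguably better. It shares 8 with the chosen route.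
- Against it: the 3-methoxyfuran component is an acid-sensitive enol ether that is not commercial, and its furfuryl electrophile is prone to polymerisation. The bulky aryl group at the propargylic carbon may slow the cyclisation. Most seriously, A6 locks the future ketone carbon and the future CH2OAc carbon into one cyclic ether. Reaching the target would need selective oxidation of the doubly benzylic ether C–H in the presence of the second benzylic ether position and a free phenol, then ring opening and acetylation.
- Comparison: both plans pass through a carbinol-level carbon between the rings (equal), but in the chosen plan its oxygen carries a removable silyl group rather than being part of a ring. The end-game from A6 would probably take more than the two steps of the chosen plan.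

Alternative 3: the C1–C(=O) bond is cut (with formal insertion into the C–O bond of an acid), leading to the ortho-silylaryl triflate A7 and 2,6-dimethoxybenzoic acid A9. In the forward step fluoride would convert A7 into the aryne A8, the carboxylate of A9 would add at C2, and the C1 aryl anion would attack the ester carbonyl; the four-membered intermediate would open to the hydroxy ketone A10.
- In its favour: it needs no transition metal, and it delivers the free C2–OH and the ketone at their final oxidation levels in one operation, without phenol protection or redox adjustment. On this point it is better than the chosen plan. A9 is commercial.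
- Against it: the site of carboxylate attack on A8 is controlled only by the CH2OCH2OCH3 arm at C6, which disfavours C1 sterically but gives little electronic bias. The regiochemical risk is therefore comparable to that of the chosen plan (equal, not lower). The acyl shift needs a short-lived aryl anion to attack the carbonyl of a di-ortho-substituted benzoate, while simple proton transfer would stop at an aryl ester. A7 is a pentasubstituted arene that again requires a long preparation.
- Step economy: the end-game from A10 (removal of the methoxymethyl group, acetylation of the primary alcohol) is two steps, equal to the chosen plan, but the total count would be higher because of A7.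

Key step: step 5

## Route

Step 1
Reactants: 1 2-bromopropene; 2 chromium hexacarbonyl
Product: 5 pentacarbonyl[methoxy(prop-1-en-2-yl)carbene]chromium, via isopropenyllithium 3 (not isolated), via lithium acylchromate 4 (not isolated)
Conditions: Li (2.1 equiv), Et2O, 0 °C; then 2, Et2O, 0 °C → rt; solvent removed, Me3OBF4, CH2Cl2, 0 °C → rt; argon throughout, rapid filtration through SiO2 (hexane)
Reagents that add atoms: trimethyloxonium tetrafluoroborate, C[O+](C)C.F[B-](F)(F)F
Why: Reductive lithiation of the vinyl bromide gives 3, which adds to a CO ligand of 2 to form acyl metalate 4, and hard O-methylation then gives the alkoxycarbene complex. This is the classical acylate-alkylation route to heteroatom-stabilised chromium carbene complexes, and lithium metal avoids pyrophoric tert-butyllithium.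

Step 2
Reactants: 6 2,6-dimethoxybenzaldehyde; 7 ethynylmagnesium bromide
Product: 8 rac-1-(2,6-dimethoxyphenyl)prop-2-yn-1-ol
Conditions: THF, 0 °C → rt; sat. aq NH4Cl
Reagents that add atoms: none
Why: Grignard addition of the acetylide to the aldehyde carbonyl. The new stereocentre forms without control as the racemate, which is acceptable because this carbon becomes the ketone carbon in step 7.

Step 3
Reactants: 8 rac-1-(2,6-dimethoxyphenyl)prop-2-yn-1-ol
Product: 9 rac-tert-butyl{[1-(2,6-dimethoxyphenyl)prop-2-yn-1-yl]oxy}dimethylsilane
Conditions: TBSCl, imidazole, DMAP (cat.), DMF, rt → 40 °C
Reagents that add atoms: tert-butyldimethylsilyl chloride, CC(C)(C)[Si](C)(C)Cl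
Why: Imidazole-promoted silylation of a secondary propargylic alcohol; the slim alkyne should leave the hydroxyl accessible despite the two ortho methoxy groups. The silyl ether supplies both the protection and the steric bulk needed in step 5.

Step 4
Reactants: 9 rac-tert-butyl{[1-(2,6-dimethoxyphenyl)prop-2-yn-1-yl]oxy}dimethylsilane
Product: 12 rac-4-[(tert-butyldimethylsilyl)oxy]-4-(2,6-dimethoxyphenyl)but-2-yn-1-yl acetate, via lithium acetylide 10 (not isolated), via lithium propargylic alkoxide 11 (not isolated)
Conditions: n-BuLi (1.0 equiv), THF, −78 °C; (CH2O)n, −78 °C → rt; Ac2O, 0 °C → rt
Reagents that add atoms: paraformaldehyde (reacts as formaldehyde), C=O; acetic anhydride, CC(=O)OC(C)=O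
Why: The terminal alkyne C–H is by far the most acidic site, acetylide 10 adds to formaldehyde released from the polymer, and alkoxide 11 is O-acylated in the same flask. Alkynylation of formaldehyde with in situ acylation is routine and saves one isolation.

Step 5
Reactants: 5 pentacarbonyl[methoxy(prop-1-en-2-yl)carbene]chromium (1.5 equiv); 12 rac-4-[(tert-butyldimethylsilyl)oxy]-4-(2,6-dimethoxyphenyl)but-2-yn-1-yl acetate
Product: 14 rac-2-{[(tert-butyldimethylsilyl)oxy](2,6-dimethoxyphenyl)methyl}-3-hydroxy-6-methoxy-5-methylbenzyl acetate, via tricarbonylchromium arene complex 13 (not isolated)
Conditions: THF (degassed, 0.05 M), 55 °C, argon; then air, daylight, Et2O, rt; Et3N-deactivated SiO2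
Reagents that add atoms: none
Why: Thermal loss of one CO ligand from 5 opens a coordination site at zerovalent chromium; alkyne 12 binds and inserts into the Cr=C bond so that the former carbene carbon (C5) bonds to the CH2OAc-bearing alkyne carbon (C6) and the other alkyne carbon (C1) becomes the carbene centre of an η3-vinylcarbene. Migratory insertion of CO at this carbon forms C1–C2 and a chromium-bound dienylketene, whose 6π-electrocyclisation onto the CH2 terminus of the isopropenyl group forms C2–C3 and gives a cyclohexadienone that tautomerises to the phenol, held first as the tricarbonylchromium complex 13. Air and daylight then oxidise the metal away under conditions too mild to attack the 4-methoxyphenol. The closest known reaction is the Dötz benzannulation of alkenyl(alkoxy)carbene chromium complexes with internal alkynes, of which this is a sterically more demanding case. Ring B is the only ring closed, a six-membered carbocycle built in a formal [3+2+1] assembly whose ring-closing event is the disrotatory 6π-electrocyclisation of the dienylketene. No stereocentre is created; the silyloxy-bearing carbon is a spectator, and the diastereomers of 13 that differ in the arene face bound to chromium converge on decomplexation. The selectivity required is the regiochemistry of alkyne insertion: the α-branched silyloxy(aryl)methyl group should avoid the CO ligands of the vinylcarbene by taking the carbene carbon, which places it next to the CO-derived C2, while the unbranched CH2OAc arm lies next to C5. An alkenyl complex in THF favours phenol formation over cyclobutenone or furan by-products, and carrying the ketone as a silyl ether keeps the alkyne electron-rich enough to bind chromium.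

Step 6
Reactants: 14 rac-2-{[(tert-butyldimethylsilyl)oxy](2,6-dimethoxyphenyl)methyl}-3-hydroxy-6-methoxy-5-methylbenzyl acetate
Product: 15 rac-2-[(2,6-dimethoxyphenyl)(hydroxy)methyl]-3-hydroxy-6-methoxy-5-methylbenzyl acetate
Conditions: TBAF, AcOH (1:1), THF, 0 °C → rt; neutral work-up, crude product used at once
Reagents that add atoms: none
Why: Fluoride-induced Si–O cleavage driven by the strong Si–F bond. Buffering with acetic acid keeps the phenol and the liberated carbinol protonated, so the acetate should be neither cleaved nor transferred, and the medium is too weakly acidic to ionise the carbinol.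

Step 7
Reactants: 15 rac-2-[(2,6-dimethoxyphenyl)(hydroxy)methyl]-3-hydroxy-6-methoxy-5-methylbenzyl acetate
Product: 16 preacredinone A, 2-(2,6-dimethoxybenzoyl)-3-hydroxy-6-methoxy-5-methylbenzyl acetate
Conditions: MnO2 (activated, excess), CH2Cl2, rt, dark
Reagents that add atoms: none
Why: Heterogeneous MnO2 oxidation of a doubly benzylic alcohol; phenols and benzylic acetates are normally left untouched, and the product is stabilised by the hydrogen bond between C2–OH and the new ketone. The only stereocentre disappears here.

## Compound list

1 | 2-bromopropene | CC(Br)=C | starting material
2 | chromium hexacarbonyl, Cr(CO)6 | O=C=[Cr](=C=O)(=C=O)(=C=O)(=C=O)=C=O | starting material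
3 | isopropenyllithium (prop-1-en-2-yllithium) | [Li]C(C)=C | intermediate
4 | lithium pentacarbonyl(2-methyl-1-oxidoprop-2-en-1-ylidene)chromate (acyl metalate) | [Li+].[O-]C(C(C)=C)=[Cr](=C=O)(=C=O)(=C=O)(=C=O)=C=O | intermediate
5 | pentacarbonyl[methoxy(prop-1-en-2-yl)carbene]chromium | COC(C(C)=C)=[Cr](=C=O)(=C=O)(=C=O)(=C=O)=C=O | intermediate
6 | 2,6-dimethoxybenzaldehyde | COc1cccc(OC)c1C=O | starting material
7 | ethynylmagnesium bromide | C#C[Mg]Br | starting material
8 | rac-1-(2,6-dimethoxyphenyl)prop-2-yn-1-ol | COc1cccc(OC)c1C(O)C#C | intermediate
9 | rac-tert-butyl{[1-(2,6-dimethoxyphenyl)prop-2-yn-1-yl]oxy}dimethylsilane | COc1cccc(OC)c1C(O[Si](C)(C)C(C)(C)C)C#C | intermediate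
10 | lithium acetylide of 9, rac-{3-[(tert-butyldimethylsilyl)oxy]-3-(2,6-dimethoxyphenyl)prop-1-yn-1-yl}lithium | COc1cccc(OC)c1C(O[Si](C)(C)C(C)(C)C)C#C[Li] | intermediate
11 | lithium rac-4-[(tert-butyldimethylsilyl)oxy]-4-(2,6-dimethoxyphenyl)but-2-yn-1-olate | COc1cccc(OC)c1C(O[Si](C)(C)C(C)(C)C)C#CC[O-].[Li+] | intermediate
12 | rac-4-[(tert-butyldimethylsilyl)oxy]-4-(2,6-dimethoxyphenyl)but-2-yn-1-yl acetate | COc1cccc(OC)c1C(O[Si](C)(C)C(C)(C)C)C#CCOC(C)=O | intermediate
13 | tricarbonyl(η6-arene)chromium complex of 14, metal bound to ring B, mixture of diastereomers | COc1cccc(OC)c1C(O[Si](C)(C)C(C)(C)C)c1c(O)cc(C)c(OC)c1COC(C)=O.O=C=[Cr](=C=O)=C=O | intermediate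
14 | rac-2-{[(tert-butyldimethylsilyl)oxy](2,6-dimethoxyphenyl)methyl}-3-hydroxy-6-methoxy-5-methylbenzyl acetate | COc1cccc(OC)c1C(O[Si](C)(C)C(C)(C)C)c1c(O)cc(C)c(OC)c1COC(C)=O | intermediate
15 | rac-2-[(2,6-dimethoxyphenyl)(hydroxy)methyl]-3-hydroxy-6-methoxy-5-methylbenzyl acetate | COc1cccc(OC)c1C(O)c1c(O)cc(C)c(OC)c1COC(C)=O | intermediate
16 | preacredinone A, 2-(2,6-dimethoxybenzoyl)-3-hydroxy-6-methoxy-5-methylbenzyl acetate | COc1cccc(OC)c1C(=O)c1c(O)cc(C)c(OC)c1COC(C)=O | target

## Step count and least certain steps

Total step count: 7. Longest linear sequence: 6 steps (steps 2 to 7, from 6); step 1 supplies the second component of step 5.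

Step 5 (key step). The most likely failure is slow coordination and insertion of the very crowded internal alkyne, so that the thermally labile carbene complex decomposes first; regiocontrol could also erode if the two propargylic arms are discriminated less well than expected. The fallback attaches ring A after the benzannulation and sets out from 5. Commercial 3,3-diethoxyprop-1-yne is hydroxymethylated and acetylated as in step 4 to 4,4-diethoxybut-2-yn-1-yl acetate F1, whose large end is a compact acetal that keeps the branched-versus-unbranched bias. Benzannulation of F1 with 5 under the conditions of step 5 should give 2-(diethoxymethyl)-3-hydroxy-6-methoxy-5-methylbenzyl acetate F2. Mild aqueous acid (PPTS, acetone/H2O) releases 2-formyl-3-hydroxy-6-methoxy-5-methylbenzyl acetate F3. Addition of 2,6-dimethoxyphenyllithium F4 (from 1,3-dimethoxybenzene and n-BuLi; 2.2 equiv, THF, −78 °C, the first equivalent being consumed by the phenol) to the aldehyde, which should outpace attack of this hindered nucleophile on the acetate, then gives 15, where the route is rejoined.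

Step 6. The liberated carbinol is doubly benzylic and sits next to a free phenol. It may ionise with loss of water towards a quinone methide and then cyclise or oligomerise, and the acetate may be cleaved or shifted under fluoride. The fallback closes the quinone-methide channel before the silyl group is removed and sets out from 14. Allylation of the phenol (allyl bromide, K2CO3, acetone) gives rac-2-{[(tert-butyldimethylsilyl)oxy](2,6-dimethoxyphenyl)methyl}-6-methoxy-5-methyl-3-(prop-2-en-1-yloxy)benzyl acetate F5. Desilylation (TBAF/AcOH) gives rac-2-[(2,6-dimethoxyphenyl)(hydroxy)methyl]-6-methoxy-5-methyl-3-(prop-2-en-1-yloxy)benzyl acetate F6. Dess–Martin periodinane gives 2-(2,6-dimethoxybenzoyl)-6-methoxy-5-methyl-3-(prop-2-en-1-yloxy)benzyl acetate F7. Palladium-catalysed allyl transfer to morpholine (Pd(PPh3)4, morpholine, THF, rt) frees the phenol and returns the route at 16.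

Step 7. Oxidation of the electron-rich 4-methoxyphenol ring (quinone formation or oxidative coupling) may compete with a slow surface oxidation of the crowded carbinol, whose C–H bond is poorly exposed. The fallback masks the phenol for the oxidation only and sets out from 15. Phenol-selective silylation (TBSCl, imidazole, CH2Cl2, 0 °C; the hindered carbinol should not react) gives rac-3-[(tert-butyldimethylsilyl)oxy]-2-[(2,6-dimethoxyphenyl)(hydroxy)methyl]-6-methoxy-5-methylbenzyl acetate F8. A homogeneous oxidant (Dess–Martin periodinane, NaHCO3, CH2Cl2) gives 3-[(tert-butyldimethylsilyl)oxy]-2-(2,6-dimethoxybenzoyl)-6-methoxy-5-methylbenzyl acetate F9. Buffered fluoride (TBAF/AcOH) cleaves the aryl silyl ether and returns the route at 16.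

Step 4. The lithium alkoxide may over-react with further formaldehyde, which would end as an acetoxymethyl ether after acylation; the polymer may depolymerise incompletely; and the base may deprotonate the doubly activated C–H next to the silyl ether, with silyl migration. The fallback forms the whole four-carbon arm in one carbonyl addition, without an organolithium on a silyl ether, and sets out from 6. Prop-2-yn-1-ol, doubly deprotonated with EtMgBr (2 equiv, THF), is added to 6 to give rac-1-(2,6-dimethoxyphenyl)but-2-yne-1,4-diol F10. The unhindered primary hydroxyl is acetylated selectively (AcCl, 2,4,6-collidine, CH2Cl2, −78 °C) to rac-4-(2,6-dimethoxyphenyl)-4-hydroxybut-2-yn-1-yl acetate F11. Silylation as in step 3 then returns the route at 12.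

## Further compounds

F1 | step 5 | 4,4-diethoxybut-2-yn-1-yl acetate | CCOC(OCC)C#CCOC(C)=O
F2 | step 5 | 2-(diethoxymethyl)-3-hydroxy-6-methoxy-5-methylbenzyl acetate | CCOC(OCC)c1c(O)cc(C)c(OC)c1COC(C)=O
F3 | step 5 | 2-formyl-3-hydroxy-6-methoxy-5-methylbenzyl acetate | O=Cc1c(O)cc(C)c(OC)c1COC(C)=O
F4 | step 5 | 2,6-dimethoxyphenyllithium | [Li]c1c(OC)cccc1OC
F5 | step 6 | rac-2-{[(tert-butyldimethylsilyl)oxy](2,6-dimethoxyphenyl)methyl}-6-methoxy-5-methyl-3-(prop-2-en-1-yloxy)benzyl acetate | COc1cccc(OC)c1C(O[Si](C)(C)C(C)(C)C)c1c(OCC=C)cc(C)c(OC)c1COC(C)=O
F6 | step 6 | rac-2-[(2,6-dimethoxyphenyl)(hydroxy)methyl]-6-methoxy-5-methyl-3-(prop-2-en-1-yloxy)benzyl acetate | COc1cccc(OC)c1C(O)c1c(OCC=C)cc(C)c(OC)c1COC(C)=O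
F7 | step 6 | 2-(2,6-dimethoxybenzoyl)-6-methoxy-5-methyl-3-(prop-2-en-1-yloxy)benzyl acetate | COc1cccc(OC)c1C(=O)c1c(OCC=C)cc(C)c(OC)c1COC(C)=O
F8 | step 7 | rac-3-[(tert-butyldimethylsilyl)oxy]-2-[(2,6-dimethoxyphenyl)(hydroxy)methyl]-6-methoxy-5-methylbenzyl acetate | COc1cccc(OC)c1C(O)c1c(O[Si](C)(C)C(C)(C)C)cc(C)c(OC)c1COC(C)=O
F9 | step 7 | 3-[(tert-butyldimethylsilyl)oxy]-2-(2,6-dimethoxybenzoyl)-6-methoxy-5-methylbenzyl acetate | COc1cccc(OC)c1C(=O)c1c(O[Si](C)(C)C(C)(C)C)cc(C)c(OC)c1COC(C)=O
F10 | step 4 | rac-1-(2,6-dimethoxyphenyl)but-2-yne-1,4-diol | COc1cccc(OC)c1C(O)C#CCO
F11 | step 4 | rac-4-(2,6-dimethoxyphenyl)-4-hydroxybut-2-yn-1-yl acetate | COc1cccc(OC)c1C(O)C#CCOC(C)=O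
A1 | alternative 1 | 2-iodo-4-methoxy-1-(methoxymethoxy)-3-[(methoxymethoxy)methyl]-5-methylbenzene | COCOCc1c(I)c(OCOC)cc(C)c1OC
A2 | alternative 1 | carbon monoxide | [C-]#[O+]
A3 | alternative 1 | 2,6-dimethoxyphenylboronic acid | COc1cccc(OC)c1B(O)O
A4 | alternative 1 | (2,6-dimethoxyphenyl){5-methoxy-2-(methoxymethoxy)-6-[(methoxymethoxy)methyl]-4-methylphenyl}methanone | COCOCc1c(C(=O)c2c(OC)cccc2OC)c(OCOC)cc(C)c1OC
A5 | alternative 2 | rac-2-({[1-(2,6-dimethoxyphenyl)prop-2-yn-1-yl]oxy}methyl)-3-methoxy-4-methylfuran | C#CC(OCc1occ(C)c1OC)c1c(OC)cccc1OC
A6 | alternative 2 | rac-3-(2,6-dimethoxyphenyl)-7-methoxy-6-methyl-1,3-dihydro-2-benzofuran-4-ol | COc1cccc(OC)c1C1OCc2c(OC)c(C)cc(O)c12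
A7 | alternative 3 | 4-methoxy-3-[(methoxymethoxy)methyl]-5-methyl-2-(trimethylsilyl)phenyl trifluoromethanesulfonate | COCOCc1c([Si](C)(C)C)c(OS(=O)(=O)C(F)(F)F)cc(C)c1OC
A8 | alternative 3 | 1,2-didehydro-4-methoxy-3-[(methoxymethoxy)methyl]-5-methylbenzene (ring B aryne) | COCOCC1=C(OC)C(C)=CC#C1
A9 | alternative 3 | 2,6-dimethoxybenzoic acid | COc1cccc(OC)c1C(O)=O
A10 | alternative 3 | (2,6-dimethoxyphenyl){2-hydroxy-5-methoxy-6-[(methoxymethoxy)methyl]-4-methylphenyl}methanone | COCOCc1c(C(=O)c2c(OC)cccc2OC)c(O)cc(C)c1OC
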